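**Retrosynthetic overview**
1. The decanoate, the aldehyde and the acetate are installed last (two acylations, one allylic oxidation) on a silyl-protected (16R)-allylic alcohol.
2. Key bond C16–C17: α-selective addition of geranylbarium chloride to a ring-bearing (E)-2-methyl enal (carbonyl allylation); C16 is then fixed by oxidation and CBS reduction.
3. The (2Z)-tetrasubstituted alkene comes from the ring ketone: kinetic vinyl triflate, Stille acetylation, conjugate reduction to a geometry-defined enol triflate, methoxycarbonylation. The C12–C16 arm grows from an allyl group.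
4. The C6/C10/C11 stereotriad comes from (S)-4-(PMB-oxy)-2-methylcyclohexenone: anti conjugate addition, trans enolate allylation, axial MeMgBr addition.
5. The single ring is never constructed: it is the benzene ring of 4-methoxy-3-methylphenol, dearomatised first and made chiral by CBS reduction.

Assumption: carbons are named by iridal numbering (C1 CHO, C2 its α-carbon, C3 OCH2, C6 ring CH, C7 ring sp2 carbon, C8/C9 ring CH2, C10 carbinol carbon, C11 quaternary carbon, C16 CH–OAc), the SMILES being read as the (6R,10S,11S,16R,2Z,14E,18E) isomer; silyl chlorides, both CBS oxazaborolidines, Ph3P=C(CH3)CHO and acid chlorides are bought and carry no number; TBDPS = tert-butyldiphenylsilyl, PMB = 4-methoxybenzyl, TES = triethylsilyl, TBS = tert-butyldimethylsilyl, TMS = trimethylsilyl.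

**Route**

Step 1
Reactants: 1 4-methoxy-3-methylphenol
Product: 2 4,4-dimethoxy-3-methylcyclohexa-2,5-dien-1-one
Conditions: PhI(OAc)2, MeOH, 0 °C
Reagents that add atoms: methanol CO
Why: Oxidative dearomatisation of a p-methoxyphenol in methanol traps the para position as the quinone monoketal, delivering all six ring carbons with the future C11 methyl in place and C10 masked.

Step 2
Reactants: 2 4,4-dimethoxy-3-methylcyclohexa-2,5-dien-1-one
Product: 3 4,4-dimethoxy-3-methylcyclohex-2-en-1-one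
Conditions: H2 (1 atm), RhCl(PPh3)3 (5 mol%), toluene, rt
Reagents that add atoms: none
Why: Chemoselective homogeneous hydrogenation reduces the unhindered disubstituted C8=C9 bond of the cross-conjugated dienone much faster than the methyl-bearing trisubstituted one.

Step 3
Reactants: 3 4,4-dimethoxy-3-methylcyclohex-2-en-1-one
Product: 4 (1S)-4,4-dimethoxy-3-methylcyclohex-2-en-1-ol
Conditions: (R)-2-methyl-CBS-oxazaborolidine (20 mol%), catecholborane, toluene, −78 °C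
Reagents that add atoms: none
Why: Corey–Bakshi–Shibata reduction with the alkenyl arm as the large group delivers hydride to one face and sets the (S)-carbinol at C7, a temporary stereocentre that later steers C6.

Step 4
Reactants: 4 (1S)-4,4-dimethoxy-3-methylcyclohex-2-en-1-ol
Product: 5 (1S)-4,4-dimethoxy-1-(PMB-oxy)-3-methylcyclohex-2-ene
Conditions: NaH, 4-methoxybenzyl chloride, Bu4NI (cat.), DMF, 0 °C to rt
Reagents that add atoms: 4-methoxybenzyl chloride COc1ccc(CCl)cc1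
Why: Williamson etherification installs a PMB group that can later be removed oxidatively without touching silyl ethers.

Step 5
Reactants: 5 (1S)-4,4-dimethoxy-1-(PMB-oxy)-3-methylcyclohex-2-ene
Product: 6 (4S)-4-(PMB-oxy)-2-methylcyclohex-2-en-1-one
Conditions: oxalic acid, THF/H2O, rt
Reagents that add atoms: water O
Why: Mild ketal hydrolysis unveils the C10 ketone next to the methyl-bearing alkene carbon, so the enone is transposed relative to 3 while the stereocentre is untouched.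

Step 6
Reactants: 7 3-bromopropan-1-ol
Product: 8 (3-bromopropoxy)(tert-butyl)diphenylsilane
Conditions: t-BuPh2SiCl, imidazole, CH2Cl2, 0 °C to rt
Reagents that add atoms: tert-butyl(chloro)diphenylsilane CC(C)(C)[Si](Cl)(c1ccccc1)c1ccccc1
Why: Standard silylation gives a robust TBDPS ether that survives the later acidic, basic and organometallic steps.

Step 7
Reactants: 6 (4S)-4-(PMB-oxy)-2-methylcyclohex-2-en-1-one; 8 (3-bromopropoxy)(tert-butyl)diphenylsilane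
Product: 10 (3S,4S)-3-[3-(TBDPS-oxy)propyl]-4-(PMB-oxy)-2-methyl-1-(TMS-oxy)cyclohex-1-ene, via Grignard reagent 9 (not isolated)
Conditions: 8, Mg, THF, rt; then CuBr·SMe2 (10 mol%), Me3SiCl, 6, THF, −78 °C
Reagents that add atoms: chlorotrimethylsilane C[Si](C)(C)Cl
Why: Copper-catalysed, silyl-chloride-accelerated conjugate addition occurs anti to the γ-alkoxy group, setting C6 trans to the PMB ether, and the enolate is trapped regiospecifically as the silyl enol ether.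

Step 8
Reactants: 10 (3S,4S)-3-[3-(TBDPS-oxy)propyl]-4-(PMB-oxy)-2-methyl-1-(TMS-oxy)cyclohex-1-ene
Product: 12 (2S,3S,4S)-2-allyl-3-[3-(TBDPS-oxy)propyl]-4-(PMB-oxy)-2-methylcyclohexan-1-one, via lithium enolate 11 (not isolated)
Conditions: MeLi, THF, 0 °C; then allyl bromide, DMPU, −78 to 0 °C
Reagents that add atoms: allyl bromide C=CCBr
Why: MeLi releases the regiodefined lithium enolate, whose C-alkylation takes place anti to the adjacent C6 substituent (2,3-trans enolate alkylation), fixing quaternary C11 with its methyl cis to the C6 chain.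

Step 9
Reactants: 12 (2S,3S,4S)-2-allyl-3-[3-(TBDPS-oxy)propyl]-4-(PMB-oxy)-2-methylcyclohexan-1-one
Product: 13 (1S,2S,3S,4S)-2-allyl-3-[3-(TBDPS-oxy)propyl]-4-(PMB-oxy)-1,2-dimethylcyclohexan-1-ol
Conditions: MeMgBr, THF, −78 to 0 °C
Reagents that add atoms: methylmagnesium bromide C[Mg]Br
Why: Grignard 1,2-addition to the chair with three equatorial substituents and an axial C11 methyl occurs axially on the face opposite that methyl, giving the equatorial (10S)-hydroxyl cis to the C11 methyl.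

Step 10
Reactants: 13 (1S,2S,3S,4S)-2-allyl-3-[3-(TBDPS-oxy)propyl]-4-(PMB-oxy)-1,2-dimethylcyclohexan-1-ol
Product: 14 (1S,2S,3S,4S)-2-allyl-3-[3-(TBDPS-oxy)propyl]-4-(PMB-oxy)-1,2-dimethyl-1-(TES-oxy)cyclohexane
Conditions: Et3SiOTf, 2,6-lutidine, CH2Cl2, −78 to 0 °C
Reagents that add atoms: triethylsilyl trifluoromethanesulfonate CC[Si](CC)(CC)OS(=O)(=O)C(F)(F)F
Why: Silyl triflate silylation caps the hindered tertiary alcohol so that it cannot interfere with the strong bases and triflating agents that follow.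

Step 11
Reactants: 14 (1S,2S,3S,4S)-2-allyl-3-[3-(TBDPS-oxy)propyl]-4-(PMB-oxy)-1,2-dimethyl-1-(TES-oxy)cyclohexane
Product: 15 (1S,2S,3S,4S)-3-allyl-2-[3-(TBDPS-oxy)propyl]-3,4-dimethyl-4-(TES-oxy)cyclohexan-1-ol
Conditions: DDQ, CH2Cl2/pH 7 buffer, 0 °C
Reagents that add atoms: none
Why: Oxidative PMB cleavage (benzylic hydride abstraction, then hydrolysis) frees only the C7 hydroxyl and leaves the silyl ethers and the alkene alone.

Step 12
Reactants: 15 (1S,2S,3S,4S)-3-allyl-2-[3-(TBDPS-oxy)propyl]-3,4-dimethyl-4-(TES-oxy)cyclohexan-1-ol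
Product: 16 (2S,3S,4S)-3-allyl-2-[3-(TBDPS-oxy)propyl]-3,4-dimethyl-4-(TES-oxy)cyclohexan-1-one
Conditions: Dess–Martin periodinane, NaHCO3, CH2Cl2, rt
Reagents that add atoms: none
Why: Buffered Dess–Martin oxidation gives the C7 ketone under non-epimerising conditions, so the adjacent C6 stereocentre is kept.

Step 13
Reactants: 16 (2S,3S,4S)-3-allyl-2-[3-(TBDPS-oxy)propyl]-3,4-dimethyl-4-(TES-oxy)cyclohexan-1-one
Product: 18 (4S,5S,6S)-5-allyl-6-[3-(TBDPS-oxy)propyl]-4,5-dimethyl-4-(TES-oxy)cyclohex-1-en-1-yl trifluoromethanesulfonate, via potassium enolate 17 (not isolated)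
Conditions: KN(SiMe3)2, THF, −78 °C; then PhNTf2, −78 to 0 °C
Reagents that add atoms: N-phenylbis(trifluoromethanesulfonimide) O=S(=O)(N(c1ccccc1)S(=O)(=O)C(F)(F)F)C(F)(F)F
Why: Kinetic deprotonation by the bulky amide takes the unhindered C8 methylene proton and not the tertiary C6–H, so enol triflate formation is regioselective and C6 is not epimerised.

Step 14
Reactants: 18 (4S,5S,6S)-5-allyl-6-[3-(TBDPS-oxy)propyl]-4,5-dimethyl-4-(TES-oxy)cyclohex-1-en-1-yl trifluoromethanesulfonate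
Product: 20 1-[(4S,5S,6S)-5-allyl-6-[3-(TBDPS-oxy)propyl]-4,5-dimethyl-4-(TES-oxy)cyclohex-1-en-1-yl]ethan-1-one, via 1-ethoxyvinyl diene 19 (not isolated)
Conditions: tributyl(1-ethoxyvinyl)stannane, Pd(PPh3)4 (5 mol%), LiCl, THF, 65 °C; then oxalic acid, THF/H2O, rt
Reagents that add atoms: tributyl(1-ethoxyvinyl)stannane CCCC[Sn](CCCC)(CCCC)C(=C)OCC; water O
Why: Stille coupling of the vinyl triflate with an acyl-anion equivalent, then enol ether hydrolysis, attaches C2 and its methyl as a methyl ketone conjugated to C7=C8.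

Step 15
Reactants: 20 1-[(4S,5S,6S)-5-allyl-6-[3-(TBDPS-oxy)propyl]-4,5-dimethyl-4-(TES-oxy)cyclohex-1-en-1-yl]ethan-1-one
Product: 22 (1Z)-1-[(2R,3S,4S)-3-allyl-2-[3-(TBDPS-oxy)propyl]-3,4-dimethyl-4-(TES-oxy)cyclohexylidene]ethyl trifluoromethanesulfonate, via lithium enolate 21 (not isolated)
Conditions: LiBH(s-Bu)3, THF, −78 °C; then PhNTf2, −78 to 0 °C
Reagents that add atoms: N-phenylbis(trifluoromethanesulfonimide) O=S(=O)(N(c1ccccc1)S(=O)(=O)C(F)(F)F)C(F)(F)F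
Why: The enone rests s-trans (carbonyl oxygen on the C6 side, acetyl methyl beside the vinylic H), so conjugate hydride addition at C8 gives the tetrasubstituted enolate with oxygen syn to C6 and O-triflation freezes that geometry.

Step 16
Reactants: 22 (1Z)-1-[(2R,3S,4S)-3-allyl-2-[3-(TBDPS-oxy)propyl]-3,4-dimethyl-4-(TES-oxy)cyclohexylidene]ethyl trifluoromethanesulfonate
Product: 23 methyl (2Z)-2-[(2R,3S,4S)-3-allyl-2-[3-(TBDPS-oxy)propyl]-3,4-dimethyl-4-(TES-oxy)cyclohexylidene]propanoate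
Conditions: Pd(OAc)2 (10 mol%), 1,3-bis(diphenylphosphino)propane, CO (1 atm), MeOH, Et3N, DMF, 60 °C
Reagents that add atoms: carbon monoxide [C-]#[O+]; methanol CO
Why: Palladium-catalysed methoxycarbonylation of an enol triflate proceeds with retention of alkene geometry, placing C1 syn to C6 as in the natural (2Z)-enal.

Step 17
Reactants: 23 methyl (2Z)-2-[(2R,3S,4S)-3-allyl-2-[3-(TBDPS-oxy)propyl]-3,4-dimethyl-4-(TES-oxy)cyclohexylidene]propanoate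
Product: 24 (2Z)-2-[(2R,3S,4S)-3-allyl-2-[3-(TBDPS-oxy)propyl]-3,4-dimethyl-4-(TES-oxy)cyclohexylidene]propan-1-ol
Conditions: i-Bu2AlH, CH2Cl2, −78 °C; aqueous potassium sodium tartrate (KNaC4H4O6) work-up
Reagents that add atoms: none
Why: Hydride reduction of the enoate to the allylic alcohol stores C1 at the alcohol level so that it cannot compete with the side-chain aldehyde chemistry.

Step 18
Reactants: 24 (2Z)-2-[(2R,3S,4S)-3-allyl-2-[3-(TBDPS-oxy)propyl]-3,4-dimethyl-4-(TES-oxy)cyclohexylidene]propan-1-ol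
Product: 25 (2Z)-2-[(2R,3S,4S)-3-allyl-2-[3-(TBDPS-oxy)propyl]-3,4-dimethyl-4-(TES-oxy)cyclohexylidene]-1-(TBS-oxy)propane
Conditions: t-BuMe2SiCl, imidazole, DMF, rt
Reagents that add atoms: tert-butyl(chloro)dimethylsilane CC(C)(C)[Si](C)(C)Cl
Why: Routine silylation protects the allylic alcohol through the organometallic and redox steps of the side chain.

Step 19
Reactants: 25 (2Z)-2-[(2R,3S,4S)-3-allyl-2-[3-(TBDPS-oxy)propyl]-3,4-dimethyl-4-(TES-oxy)cyclohexylidene]-1-(TBS-oxy)propane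
Product: 27 3-[(1S,2R,3Z,6S)-2-[3-(TBDPS-oxy)propyl]-1,6-dimethyl-3-[1-(TBS-oxy)propan-2-ylidene]-6-(TES-oxy)cyclohexyl]propan-1-ol, via B-alkyl-9-BBN adduct 26 (not isolated)
Conditions: 9-BBN, THF, rt; then NaOH, H2O2, 0 °C
Reagents that add atoms: hydrogen peroxide OO
Why: Hydroboration–oxidation with the bulky borane is anti-Markovnikov and touches only the monosubstituted alkene, not the tetrasubstituted ring alkene.

Step 20
Reactants: 27 3-[(1S,2R,3Z,6S)-2-[3-(TBDPS-oxy)propyl]-1,6-dimethyl-3-[1-(TBS-oxy)propan-2-ylidene]-6-(TES-oxy)cyclohexyl]propan-1-ol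
Product: 28 3-[(1S,2R,3Z,6S)-2-[3-(TBDPS-oxy)propyl]-1,6-dimethyl-3-[1-(TBS-oxy)propan-2-ylidene]-6-(TES-oxy)cyclohexyl]propanal
Conditions: Dess–Martin periodinane, NaHCO3, CH2Cl2, rt
Reagents that add atoms: none
Why: Dess–Martin oxidation gives the C14 aldehyde without over-oxidation or silyl loss.

Step 21
Reactants: 28 3-[(1S,2R,3Z,6S)-2-[3-(TBDPS-oxy)propyl]-1,6-dimethyl-3-[1-(TBS-oxy)propan-2-ylidene]-6-(TES-oxy)cyclohexyl]propanal
Product: 29 (2E)-5-[(1S,2R,3Z,6S)-2-[3-(TBDPS-oxy)propyl]-1,6-dimethyl-3-[1-(TBS-oxy)propan-2-ylidene]-6-(TES-oxy)cyclohexyl]-2-methylpent-2-enal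
Conditions: Ph3P=C(CH3)CHO, toluene, 90 °C
Reagents that add atoms: 2-(triphenylphosphoranylidene)propanal CC(C=O)=P(c1ccccc1)(c1ccccc1)c1ccccc1
Why: Wittig olefination with the stabilised formyl ylide gives the (E)-2-methyl enal directly, setting the C14=C15 geometry and leaving C16 as the aldehyde.

Step 22
Reactants: 29 (2E)-5-[(1S,2R,3Z,6S)-2-[3-(TBDPS-oxy)propyl]-1,6-dimethyl-3-[1-(TBS-oxy)propan-2-ylidene]-6-(TES-oxy)cyclohexyl]-2-methylpent-2-enal; 30 geranyl chloride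
Product: 32 (3E,7E)-1-[(1S,2R,3Z,6S)-2-[3-(TBDPS-oxy)propyl]-1,6-dimethyl-3-[1-(TBS-oxy)propan-2-ylidene]-6-(TES-oxy)cyclohexyl]-4,8,12-trimethyltrideca-3,7,11-trien-5-ol (both C5 epimers), via geranylbarium chloride 31 (not isolated)
Conditions: BaI2, lithium biphenylide (LiC12H10, 2 equiv), THF, rt (activated Ba); 30, −78 °C; then 29, −78 °C
Reagents that add atoms: none
Why: Carbonyl allylation with an allylic barium reagent attacks the aldehyde through the α-carbon with retention of the E-alkene and 1,2-selectivity towards the enal, forging C16–C17 as the linear homoallylic alcohol; C16 forms unselectively and is corrected in steps 23 and 24.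

Step 23
Reactants: 32 (3E,7E)-1-[(1S,2R,3Z,6S)-2-[3-(TBDPS-oxy)propyl]-1,6-dimethyl-3-[1-(TBS-oxy)propan-2-ylidene]-6-(TES-oxy)cyclohexyl]-4,8,12-trimethyltrideca-3,7,11-trien-5-ol (both C5 epimers)
Product: 33 (3E,7E)-1-[(1S,2R,3Z,6S)-2-[3-(TBDPS-oxy)propyl]-1,6-dimethyl-3-[1-(TBS-oxy)propan-2-ylidene]-6-(TES-oxy)cyclohexyl]-4,8,12-trimethyltrideca-3,7,11-trien-5-one
Conditions: Dess–Martin periodinane, NaHCO3, CH2Cl2, 0 °C
Reagents that add atoms: none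
Why: Buffered Dess–Martin oxidation converts both epimers into one dienone without moving the skipped C18=C19 double bond into conjugation.

Step 24
Reactants: 33 (3E,7E)-1-[(1S,2R,3Z,6S)-2-[3-(TBDPS-oxy)propyl]-1,6-dimethyl-3-[1-(TBS-oxy)propan-2-ylidene]-6-(TES-oxy)cyclohexyl]-4,8,12-trimethyltrideca-3,7,11-trien-5-one
Product: 34 (3E,5R,7E)-1-[(1S,2R,3Z,6S)-2-[3-(TBDPS-oxy)propyl]-1,6-dimethyl-3-[1-(TBS-oxy)propan-2-ylidene]-6-(TES-oxy)cyclohexyl]-4,8,12-trimethyltrideca-3,7,11-trien-5-ol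
Conditions: (S)-2-methyl-CBS-oxazaborolidine (1 equiv), catecholborane, toluene, −78 °C
Reagents that add atoms: none
Why: Corey–Bakshi–Shibata reduction treats the α-methyl alkenyl group as the large substituent, so the (S)-catalyst delivers hydride to give the (16R)-alcohol, and catecholborane does not hydroborate the alkenes.

Step 25
Reactants: 34 (3E,5R,7E)-1-[(1S,2R,3Z,6S)-2-[3-(TBDPS-oxy)propyl]-1,6-dimethyl-3-[1-(TBS-oxy)propan-2-ylidene]-6-(TES-oxy)cyclohexyl]-4,8,12-trimethyltrideca-3,7,11-trien-5-ol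
Product: 35 (3E,5R,7E)-1-[(1S,2R,3Z,6S)-2-[3-(TBDPS-oxy)propyl]-1,6-dimethyl-3-[1-(TBS-oxy)propan-2-ylidene]-6-(TES-oxy)cyclohexyl]-4,8,12-trimethyltrideca-3,7,11-trien-5-yl acetate
Conditions: Ac2O, pyridine, DMAP (cat.), CH2Cl2, 0 °C to rt
Reagents that add atoms: acetic anhydride CC(=O)OC(C)=O
Why: Nucleophile-catalysed acylation esterifies the only free hydroxyl, the C16 alcohol, with retention.

Step 26
Reactants: 35 (3E,5R,7E)-1-[(1S,2R,3Z,6S)-2-[3-(TBDPS-oxy)propyl]-1,6-dimethyl-3-[1-(TBS-oxy)propan-2-ylidene]-6-(TES-oxy)cyclohexyl]-4,8,12-trimethyltrideca-3,7,11-trien-5-yl acetate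
Product: 36 (3E,5R,7E)-1-[(1S,2R,3Z,6S)-6-hydroxy-3-(1-hydroxypropan-2-ylidene)-2-(3-hydroxypropyl)-1,6-dimethylcyclohexyl]-4,8,12-trimethyltrideca-3,7,11-trien-5-yl acetate
Conditions: HF·pyridine, pyridine, THF, 0 °C to rt
Reagents that add atoms: none
Why: Fluoride-driven global desilylation removes the TBS, TES and TBDPS groups while the acetate and the polyene are inert to buffered HF.

Step 27
Reactants: 36 (3E,5R,7E)-1-[(1S,2R,3Z,6S)-6-hydroxy-3-(1-hydroxypropan-2-ylidene)-2-(3-hydroxypropyl)-1,6-dimethylcyclohexyl]-4,8,12-trimethyltrideca-3,7,11-trien-5-yl acetate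
Product: 37 (3E,5R,7E)-1-[(1S,2R,3Z,6S)-6-hydroxy-2-(3-hydroxypropyl)-1,6-dimethyl-3-(1-oxopropan-2-ylidene)cyclohexyl]-4,8,12-trimethyltrideca-3,7,11-trien-5-yl acetate
Conditions: MnO2, CH2Cl2, rt
Reagents that add atoms: none
Why: Allylic oxidation with MnO2 converts only the allylic primary alcohol into the (2Z)-enal and leaves the saturated primary and the tertiary hydroxyls.

Step 28
Reactants: 37 (3E,5R,7E)-1-[(1S,2R,3Z,6S)-6-hydroxy-2-(3-hydroxypropyl)-1,6-dimethyl-3-(1-oxopropan-2-ylidene)cyclohexyl]-4,8,12-trimethyltrideca-3,7,11-trien-5-yl acetate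
Product: 38 3-[(1R,2S,3S,6Z)-2-[(3E,5R,7E)-5-(acetyloxy)-4,8,12-trimethyltrideca-3,7,11-trien-1-yl]-3-hydroxy-2,3-dimethyl-6-(1-oxopropan-2-ylidene)cyclohexyl]propyl decanoate
Conditions: decanoyl chloride, pyridine, DMAP (cat.), CH2Cl2, 0 °C
Reagents that add atoms: decanoyl chloride CCCCCCCCCC(=O)Cl
Why: Acylation esterifies the primary C3 hydroxyl, while the hindered tertiary C10 hydroxyl next to the quaternary carbon does not react.

**Compound list**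

1 | 4-methoxy-3-methylphenol | COc1ccc(O)cc1C | starting material
2 | 4,4-dimethoxy-3-methylcyclohexa-2,5-dien-1-one | COC1(OC)C=CC(=O)C=C1C | intermediate
3 | 4,4-dimethoxy-3-methylcyclohex-2-en-1-one | COC1(OC)CCC(=O)C=C1C | intermediate
4 | (1S)-4,4-dimethoxy-3-methylcyclohex-2-en-1-ol | O[C@@H]1C=C(C)C(OC)(OC)CC1 | intermediate
5 | (1S)-4,4-dimethoxy-1-(PMB-oxy)-3-methylcyclohex-2-ene | COc1ccc(CO[C@@H]2C=C(C)C(OC)(OC)CC2)cc1 | intermediate
6 | (4S)-4-(PMB-oxy)-2-methylcyclohex-2-en-1-one | O=C1CC[C@H](OCc2ccc(OC)cc2)C=C1C | intermediate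
7 | 3-bromopropan-1-ol | OCCCBr | starting material
8 | (3-bromopropoxy)(tert-butyl)diphenylsilane | CC(C)(C)[Si](OCCCBr)(c1ccccc1)c1ccccc1 | intermediate
9 | {3-[(tert-butyldiphenylsilyl)oxy]propyl}magnesium bromide | CC(C)(C)[Si](OCCC[Mg]Br)(c1ccccc1)c1ccccc1 | intermediate
10 | (3S,4S)-3-[3-(TBDPS-oxy)propyl]-4-(PMB-oxy)-2-methyl-1-(TMS-oxy)cyclohex-1-ene | CC(C)(C)[Si](c2ccccc2)(c3ccccc3)OCCC[C@@H]1[C@@H](OCc4ccc(OC)cc4)CCC(O[Si](C)(C)C)=C1C | intermediate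
11 | lithium (3S,4S)-3-[3-(TBDPS-oxy)propyl]-4-(PMB-oxy)-2-methylcyclohex-1-en-1-olate | CC(C)(C)[Si](c2ccccc2)(c3ccccc3)OCCC[C@@H]1[C@@H](OCc4ccc(OC)cc4)CCC(O[Li])=C1C | intermediate
12 | (2S,3S,4S)-2-allyl-3-[3-(TBDPS-oxy)propyl]-4-(PMB-oxy)-2-methylcyclohexan-1-one | CC(C)(C)[Si](c2ccccc2)(c3ccccc3)OCCC[C@@H]1[C@@H](OCc4ccc(OC)cc4)CCC(=O)[C@@]1(C)CC=C | intermediate
13 | (1S,2S,3S,4S)-2-allyl-3-[3-(TBDPS-oxy)propyl]-4-(PMB-oxy)-1,2-dimethylcyclohexan-1-ol | CC(C)(C)[Si](c2ccccc2)(c3ccccc3)OCCC[C@@H]1[C@@H](OCc4ccc(OC)cc4)CC[C@](C)(O)[C@@]1(C)CC=C | intermediate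
14 | (1S,2S,3S,4S)-2-allyl-3-[3-(TBDPS-oxy)propyl]-4-(PMB-oxy)-1,2-dimethyl-1-(TES-oxy)cyclohexane | CC(C)(C)[Si](c2ccccc2)(c3ccccc3)OCCC[C@@H]1[C@@H](OCc4ccc(OC)cc4)CC[C@](C)(O[Si](CC)(CC)CC)[C@@]1(C)CC=C | intermediate
15 | (1S,2S,3S,4S)-3-allyl-2-[3-(TBDPS-oxy)propyl]-3,4-dimethyl-4-(TES-oxy)cyclohexan-1-ol | CC(C)(C)[Si](c2ccccc2)(c3ccccc3)OCCC[C@@H]1[C@@H](O)CC[C@](C)(O[Si](CC)(CC)CC)[C@@]1(C)CC=C | intermediate
16 | (2S,3S,4S)-3-allyl-2-[3-(TBDPS-oxy)propyl]-3,4-dimethyl-4-(TES-oxy)cyclohexan-1-one | CC(C)(C)[Si](c2ccccc2)(c3ccccc3)OCCC[C@@H]1C(=O)CC[C@](C)(O[Si](CC)(CC)CC)[C@@]1(C)CC=C | intermediate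
17 | potassium (4S,5S,6S)-5-allyl-6-[3-(TBDPS-oxy)propyl]-4,5-dimethyl-4-(TES-oxy)cyclohex-1-en-1-olate | CC(C)(C)[Si](c2ccccc2)(c3ccccc3)OCCC[C@@H]1C(O[K])=CC[C@](C)(O[Si](CC)(CC)CC)[C@@]1(C)CC=C | intermediate
18 | (4S,5S,6S)-5-allyl-6-[3-(TBDPS-oxy)propyl]-4,5-dimethyl-4-(TES-oxy)cyclohex-1-en-1-yl trifluoromethanesulfonate | CC(C)(C)[Si](c2ccccc2)(c3ccccc3)OCCC[C@@H]1C(OS(=O)(=O)C(F)(F)F)=CC[C@](C)(O[Si](CC)(CC)CC)[C@@]1(C)CC=C | intermediate
19 | (4S,5S,6S)-5-allyl-6-[3-(TBDPS-oxy)propyl]-1-(1-ethoxyethenyl)-4,5-dimethyl-4-(TES-oxy)cyclohex-1-ene | CC(C)(C)[Si](c2ccccc2)(c3ccccc3)OCCC[C@@H]1C(C(=C)OCC)=CC[C@](C)(O[Si](CC)(CC)CC)[C@@]1(C)CC=C | intermediate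
20 | 1-[(4S,5S,6S)-5-allyl-6-[3-(TBDPS-oxy)propyl]-4,5-dimethyl-4-(TES-oxy)cyclohex-1-en-1-yl]ethan-1-one | CC(C)(C)[Si](c2ccccc2)(c3ccccc3)OCCC[C@@H]1C(C(C)=O)=CC[C@](C)(O[Si](CC)(CC)CC)[C@@]1(C)CC=C | intermediate
21 | lithium (1Z)-1-[(2R,3S,4S)-3-allyl-2-[3-(TBDPS-oxy)propyl]-3,4-dimethyl-4-(TES-oxy)cyclohexylidene]ethan-1-olate | CC(C)(C)[Si](c2ccccc2)(c3ccccc3)OCCC[C@@H]1/C(=C(/C)O[Li])CC[C@](C)(O[Si](CC)(CC)CC)[C@@]1(C)CC=C | intermediate
22 | (1Z)-1-[(2R,3S,4S)-3-allyl-2-[3-(TBDPS-oxy)propyl]-3,4-dimethyl-4-(TES-oxy)cyclohexylidene]ethyl trifluoromethanesulfonate | CC(C)(C)[Si](c2ccccc2)(c3ccccc3)OCCC[C@@H]1/C(=C(/C)OS(=O)(=O)C(F)(F)F)CC[C@](C)(O[Si](CC)(CC)CC)[C@@]1(C)CC=C | intermediate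
23 | methyl (2Z)-2-[(2R,3S,4S)-3-allyl-2-[3-(TBDPS-oxy)propyl]-3,4-dimethyl-4-(TES-oxy)cyclohexylidene]propanoate | CC(C)(C)[Si](c2ccccc2)(c3ccccc3)OCCC[C@@H]1/C(=C(/C)C(=O)OC)CC[C@](C)(O[Si](CC)(CC)CC)[C@@]1(C)CC=C | intermediate
24 | (2Z)-2-[(2R,3S,4S)-3-allyl-2-[3-(TBDPS-oxy)propyl]-3,4-dimethyl-4-(TES-oxy)cyclohexylidene]propan-1-ol | CC(C)(C)[Si](c2ccccc2)(c3ccccc3)OCCC[C@@H]1/C(=C(/C)CO)CC[C@](C)(O[Si](CC)(CC)CC)[C@@]1(C)CC=C | intermediate
25 | (2Z)-2-[(2R,3S,4S)-3-allyl-2-[3-(TBDPS-oxy)propyl]-3,4-dimethyl-4-(TES-oxy)cyclohexylidene]-1-(TBS-oxy)propane | CC(C)(C)[Si](c2ccccc2)(c3ccccc3)OCCC[C@@H]1/C(=C(/C)CO[Si](C)(C)C(C)(C)C)CC[C@](C)(O[Si](CC)(CC)CC)[C@@]1(C)CC=C | intermediate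
26 | 9-{3-[(1S,2R,3Z,6S)-2-[3-(TBDPS-oxy)propyl]-1,6-dimethyl-3-[1-(TBS-oxy)propan-2-ylidene]-6-(TES-oxy)cyclohexyl]propyl}-9-borabicyclo[3.3.1]nonane | CC(C)(C)[Si](c2ccccc2)(c3ccccc3)OCCC[C@@H]1/C(=C(/C)CO[Si](C)(C)C(C)(C)C)CC[C@](C)(O[Si](CC)(CC)CC)[C@@]1(C)CCCB5C6CCCC5CCC6 | intermediate
27 | 3-[(1S,2R,3Z,6S)-2-[3-(TBDPS-oxy)propyl]-1,6-dimethyl-3-[1-(TBS-oxy)propan-2-ylidene]-6-(TES-oxy)cyclohexyl]propan-1-ol | CC(C)(C)[Si](c2ccccc2)(c3ccccc3)OCCC[C@@H]1/C(=C(/C)CO[Si](C)(C)C(C)(C)C)CC[C@](C)(O[Si](CC)(CC)CC)[C@@]1(C)CCCO | intermediate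
28 | 3-[(1S,2R,3Z,6S)-2-[3-(TBDPS-oxy)propyl]-1,6-dimethyl-3-[1-(TBS-oxy)propan-2-ylidene]-6-(TES-oxy)cyclohexyl]propanal | CC(C)(C)[Si](c2ccccc2)(c3ccccc3)OCCC[C@@H]1/C(=C(/C)CO[Si](C)(C)C(C)(C)C)CC[C@](C)(O[Si](CC)(CC)CC)[C@@]1(C)CCC=O | intermediate
29 | (2E)-5-[(1S,2R,3Z,6S)-2-[3-(TBDPS-oxy)propyl]-1,6-dimethyl-3-[1-(TBS-oxy)propan-2-ylidene]-6-(TES-oxy)cyclohexyl]-2-methylpent-2-enal | CC(C)(C)[Si](c2ccccc2)(c3ccccc3)OCCC[C@@H]1/C(=C(/C)CO[Si](C)(C)C(C)(C)C)CC[C@](C)(O[Si](CC)(CC)CC)[C@@]1(C)CC/C=C(\C)C=O | intermediate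
30 | geranyl chloride, (2E)-1-chloro-3,7-dimethylocta-2,6-diene | CC(C)=CCC/C(C)=C/CCl | starting material
31 | geranylbarium chloride | CC(C)=CCC/C(C)=C/C[Ba]Cl | intermediate
32 | (3E,7E)-1-[(1S,2R,3Z,6S)-2-[3-(TBDPS-oxy)propyl]-1,6-dimethyl-3-[1-(TBS-oxy)propan-2-ylidene]-6-(TES-oxy)cyclohexyl]-4,8,12-trimethyltrideca-3,7,11-trien-5-ol (both C5 epimers) | CC(C)(C)[Si](c2ccccc2)(c3ccccc3)OCCC[C@@H]1/C(=C(/C)CO[Si](C)(C)C(C)(C)C)CC[C@](C)(O[Si](CC)(CC)CC)[C@@]1(C)CC/C=C(\C)C(O)C/C=C(\C)CCC=C(C)C | intermediate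
33 | (3E,7E)-1-[(1S,2R,3Z,6S)-2-[3-(TBDPS-oxy)propyl]-1,6-dimethyl-3-[1-(TBS-oxy)propan-2-ylidene]-6-(TES-oxy)cyclohexyl]-4,8,12-trimethyltrideca-3,7,11-trien-5-one | CC(C)(C)[Si](c2ccccc2)(c3ccccc3)OCCC[C@@H]1/C(=C(/C)CO[Si](C)(C)C(C)(C)C)CC[C@](C)(O[Si](CC)(CC)CC)[C@@]1(C)CC/C=C(\C)C(=O)C/C=C(\C)CCC=C(C)C | intermediate
34 | (3E,5R,7E)-1-[(1S,2R,3Z,6S)-2-[3-(TBDPS-oxy)propyl]-1,6-dimethyl-3-[1-(TBS-oxy)propan-2-ylidene]-6-(TES-oxy)cyclohexyl]-4,8,12-trimethyltrideca-3,7,11-trien-5-ol | CC(C)(C)[Si](c2ccccc2)(c3ccccc3)OCCC[C@@H]1/C(=C(/C)CO[Si](C)(C)C(C)(C)C)CC[C@](C)(O[Si](CC)(CC)CC)[C@@]1(C)CC/C=C(\C)[C@@H](C/C=C(\C)CCC=C(C)C)O | intermediate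
35 | (3E,5R,7E)-1-[(1S,2R,3Z,6S)-2-[3-(TBDPS-oxy)propyl]-1,6-dimethyl-3-[1-(TBS-oxy)propan-2-ylidene]-6-(TES-oxy)cyclohexyl]-4,8,12-trimethyltrideca-3,7,11-trien-5-yl acetate | CC(C)(C)[Si](c2ccccc2)(c3ccccc3)OCCC[C@@H]1/C(=C(/C)CO[Si](C)(C)C(C)(C)C)CC[C@](C)(O[Si](CC)(CC)CC)[C@@]1(C)CC/C=C(\C)[C@@H](C/C=C(\C)CCC=C(C)C)OC(C)=O | intermediate
36 | (3E,5R,7E)-1-[(1S,2R,3Z,6S)-6-hydroxy-3-(1-hydroxypropan-2-ylidene)-2-(3-hydroxypropyl)-1,6-dimethylcyclohexyl]-4,8,12-trimethyltrideca-3,7,11-trien-5-yl acetate | OCCC[C@@H]1/C(=C(/C)CO)CC[C@](C)(O)[C@@]1(C)CC/C=C(\C)[C@@H](C/C=C(\C)CCC=C(C)C)OC(C)=O | intermediate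
37 | (3E,5R,7E)-1-[(1S,2R,3Z,6S)-6-hydroxy-2-(3-hydroxypropyl)-1,6-dimethyl-3-(1-oxopropan-2-ylidene)cyclohexyl]-4,8,12-trimethyltrideca-3,7,11-trien-5-yl acetate | OCCC[C@@H]1/C(=C(/C)C=O)CC[C@](C)(O)[C@@]1(C)CC/C=C(\C)[C@@H](C/C=C(\C)CCC=C(C)C)OC(C)=O | intermediate
38 | 3-[(1R,2S,3S,6Z)-2-[(3E,5R,7E)-5-(acetyloxy)-4,8,12-trimethyltrideca-3,7,11-trien-1-yl]-3-hydroxy-2,3-dimethyl-6-(1-oxopropan-2-ylidene)cyclohexyl]propyl decanoate (CNP0199124.2) | CCCCCCCCCC(=O)OCCC[C@@H]1/C(=C(/C)C=O)CC[C@](C)(O)[C@@]1(C)CC/C=C(\C)[C@@H](C/C=C(\C)CCC=C(C)C)OC(C)=O | target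

**Totals**

Total step count: 28. Longest linear sequence: 27 steps (1 to 38 through steps 1–5 and 7–28; step 6 is a one-step branch).

**Steps most likely to fail, with fallbacks**

Step 8 (quaternary centre by enolate allylation). The risk is a poor anti/syn ratio, or proton transfer before alkylation. The fallback sets out from 10 and comes back at 12. Cleave 10 with MeLi as before and quench the lithium enolate 11 with allyl chloroformate to give the allyl enol carbonate F1. Treat it with Pd(PPh3)4 in THF at rt: ionisation, loss of CO2 and recombination of the enolate with the allyl fragment (decarboxylative Tsuji allylation) put the allyl group on C11, again anti to the C6 chain, giving 12.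

Step 15 (conjugate reduction and enol triflate geometry). The risks are 1,2-reduction of the methyl ketone and erosion of enolate geometry. The fallback sets out from 16 and comes back at 23. Ramirez olefination (CBr4, PPh3, Zn, CH2Cl2) converts ketone 16 into the 1,1-dibromoalkene F2. The bromine syn to the ring CH2 (C8) is the less hindered one and is replaced first in a Negishi coupling (MeZnCl, Pd(PPh3)4, THF), giving the (Z)-bromoalkene F3 with bromine syn to C6. Bromine–lithium exchange (t-BuLi, THF, −78 °C) gives the vinyllithium F4, which is quenched with methyl chloroformate with retention to give ester 23.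

Step 22 (α-selective allylbarium addition). The risks are γ-attack giving the branched isomer and loss of E-geometry if the reagent warms. The fallback sets out from 30 and 29 and comes back at 33, so step 23 is skipped. Displace 30 with PhSO2Na in DMF to give geranyl phenyl sulfone F5. Deprotonate with n-BuLi (THF, −78 °C) to the lithiated sulfone F6, which adds to enal 29 through its α-carbon to give the β-hydroxy sulfone F7. Dess–Martin oxidation gives the β-keto sulfone F8, and reductive desulfonylation with SmI2 (THF/MeOH, −78 °C) gives dienone 33.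

**Further compounds**

F1 | step 8 | allyl (3S,4S)-3-[3-(TBDPS-oxy)propyl]-4-(PMB-oxy)-2-methylcyclohex-1-en-1-yl carbonate | CC(C)(C)[Si](c2ccccc2)(c3ccccc3)OCCC[C@@H]1[C@@H](OCc4ccc(OC)cc4)CCC(OC(=O)OCC=C)=C1C
F2 | step 15 | (1S,2S,3S)-2-allyl-1-[3-(TBDPS-oxy)propyl]-6-(dibromomethylidene)-2,3-dimethyl-3-(TES-oxy)cyclohexane | CC(C)(C)[Si](c2ccccc2)(c3ccccc3)OCCC[C@@H]1C(=C(Br)Br)CC[C@](C)(O[Si](CC)(CC)CC)[C@@]1(C)CC=C
F3 | step 15 | (1S,2S,3S,6Z)-2-allyl-6-(1-bromoethylidene)-1-[3-(TBDPS-oxy)propyl]-2,3-dimethyl-3-(TES-oxy)cyclohexane | CC(C)(C)[Si](c2ccccc2)(c3ccccc3)OCCC[C@@H]1/C(=C(/C)Br)CC[C@](C)(O[Si](CC)(CC)CC)[C@@]1(C)CC=C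
F4 | step 15 | vinyllithium from F3, lithium in place of bromine with the same alkene geometry | CC(C)(C)[Si](c2ccccc2)(c3ccccc3)OCCC[C@@H]1/C(=C(/C)[Li])CC[C@](C)(O[Si](CC)(CC)CC)[C@@]1(C)CC=C
F5 | step 22 | geranyl phenyl sulfone, {[(2E)-3,7-dimethylocta-2,6-dien-1-yl]sulfonyl}benzene | CC(C)=CCC/C(C)=C/CS(=O)(=O)c1ccccc1
F6 | step 22 | 1-lithio derivative of geranyl phenyl sulfone | CC(C)=CCC/C(C)=C/C([Li])S(=O)(=O)c1ccccc1
F7 | step 22 | (3E,7E)-6-(phenylsulfonyl) derivative of alcohol 32 (mixture of diastereomers at C5 and C6 of the chain) | CC(C)(C)[Si](c2ccccc2)(c3ccccc3)OCCC[C@@H]1/C(=C(/C)CO[Si](C)(C)C(C)(C)C)CC[C@](C)(O[Si](CC)(CC)CC)[C@@]1(C)CC/C=C(\C)C(O)C(/C=C(\C)CCC=C(C)C)S(=O)(=O)c5ccccc5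
F8 | step 22 | (3E,7E)-6-(phenylsulfonyl) derivative of ketone 33 | CC(C)(C)[Si](c2ccccc2)(c3ccccc3)OCCC[C@@H]1/C(=C(/C)CO[Si](C)(C)C(C)(C)C)CC[C@](C)(O[Si](CC)(CC)CC)[C@@]1(C)CC/C=C(\C)C(=O)C(/C=C(\C)CCC=C(C)C)S(=O)(=O)c5ccccc5
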